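The route rests on cutting the C2=C3 enamide bond of the epoxycyclohexenone ring (C1–C6), read as a dehydroamino ketone. An intramolecular Horner–Wadsworth–Emmons olefination joins C2, an α-amido-β-ketophosphonate carbon carrying the complete trienamide, to the non-enolisable C3 aldehyde on quaternary C4. It closes the carbocycle with oxirane, C4 carbinol and vinylstannane in place and erases the stereorandom C1/C2 centres of its precursor. That precursor is an opened pyranose: C3–C4–C5–C6–C1 come from furfuryl alcohol by Achmatowicz rearrangement, dynamic kinetic acylation, epoxidation and vinyllithium addition, so that C2–N finally takes the place of the pyranose ring oxygen.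

Key step: step 15

Numbering used throughout (target ring): C1 ketone carbon, C2 N-bearing alkene carbon, C3 alkene CH, C4 carbinol carbon, C5 and C6 oxirane carbons (C6 next to C1).
Assumption: in step 10 (R)-benzotetramisole is taken to acylate the lactol enantiomer leading to 18 faster. If the sense of induction is the opposite, the equally available (S)-catalyst is used.

Step 1
Reactants: 1 (E)-4-methylpent-2-enal; 2 triethyl 4-phosphonocrotonate
Product: 3 ethyl (2E,4E,6E)-8-methylnona-2,4,6-trienoate
Conditions: LiHMDS, THF, −78 → 0 °C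
Reagents that add atoms: none
Why: Vinylogous Horner–Wadsworth–Emmons olefination: the lithiated phosphonocrotonate attacks the enal through the carbon next to phosphorus and the stabilised carbanion should give the new C4=C5 bond with E geometry, the two existing E alkenes being untouched.

Step 2
Reactants: 3 ethyl (2E,4E,6E)-8-methylnona-2,4,6-trienoate
Product: 4 (2E,4E,6E)-8-methylnona-2,4,6-trienoic acid
Conditions: LiOH, THF/MeOH/H2O, rt; then aq. HCl
Reagents that add atoms: lithium hydroxide, [Li+].[OH-]
Why: Ester saponification under mild aqueous base, which leaves the conjugated E,E,E-triene unchanged.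

Step 3
Reactants: 4 (2E,4E,6E)-8-methylnona-2,4,6-trienoic acid; 5 diethyl (aminomethyl)phosphonate (free base)
Product: 7 diethyl {[(2E,4E,6E)-8-methylnona-2,4,6-trienamido]methyl}phosphonate, via (2E,4E,6E)-8-methylnona-2,4,6-trienoyl chloride 6 (not isolated)
Conditions: (COCl)2, cat. DMF, CH2Cl2, 0 °C; then 5, Et3N, CH2Cl2, 0 °C → rt
Reagents that add atoms: none
Why: Acid chloride formation by Vilsmeier-type activation followed by Schotten–Baumann-type N-acylation of the primary amine, the phosphonate ester being inert.

Step 4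
Reactants: 8 ethyl (E)-4-oxobut-2-enoate
Product: 9 ethyl (2E,4E)-5-iodopenta-2,4-dienoate
Conditions: CHI3, CrCl2, THF, 0 °C
Reagents that add atoms: iodoform, IC(I)I
Why: Takai olefination: the gem-dichromium species from iodoform adds chemoselectively to the aldehyde and elimination should set the new vinyl iodide E, the enoate being left alone.

Step 5
Reactants: 9 ethyl (2E,4E)-5-iodopenta-2,4-dienoate
Product: 10 (2E,4E)-5-iodopenta-2,4-dienoic acid
Conditions: LiOH, THF/H2O, 0 °C → rt, dark; then aq. HCl
Reagents that add atoms: lithium hydroxide, [Li+].[OH-]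
Why: Ester saponification at low temperature, to which the vinyl iodide and the diene are inert.

Step 6
Reactants: 11 cyclopentane-1,3-dione
Product: 12 2-nitrocyclopentane-1,3-dione (enol form, 3-hydroxy-2-nitrocyclopent-2-en-1-one)
Conditions: fuming HNO3, CH2Cl2, 0 °C
Reagents that add atoms: nitric acid, O[N+](=O)[O-]
Why: Electrophilic nitration of the fully enolised 1,3-dione at its only nucleophilic carbon, C2.

Step 7
Reactants: 12 2-nitrocyclopentane-1,3-dione
Product: 13 2-amino-3-hydroxycyclopent-2-en-1-one hydrochloride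
Conditions: H2 (1 atm), Pd/C, HCl, MeOH, rt
Reagents that add atoms: hydrogen chloride, Cl
Why: Catalytic hydrogenation of the nitro group; the vinylogous acid is not reduced and HCl traps the amine as its salt, which blocks self-condensation.

Step 8
Reactants: 10 (2E,4E)-5-iodopenta-2,4-dienoic acid; 13 2-amino-3-hydroxycyclopent-2-en-1-one hydrochloride
Product: 15 (2E,4E)-N-(2-hydroxy-5-oxocyclopent-1-en-1-yl)-5-iodopenta-2,4-dienamide, via (2E,4E)-5-iodopenta-2,4-dienoyl chloride 14 (not isolated)
Conditions: (COCl)2, cat. DMF, CH2Cl2, 0 °C; then 13, Et3N, THF, −20 °C → rt, dark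
Reagents that add atoms: none
Why: Acid chloride formation and N-acylation of the liberated amine; any O-acylated enol should pass its acyl group to the neighbouring nitrogen (O→N acyl shift).

Step 9
Reactants: 16 furfuryl alcohol
Product: 17 6-hydroxy-2H-pyran-3(6H)-one (racemic lactol)
Conditions: NBS, NaHCO3, THF/H2O, 0 °C
Reagents that add atoms: water, O
Why: Achmatowicz rearrangement: bromonium-induced 2,5-oxidation of the furan, hydrolysis to the Z-keto enal and closure of the primary alcohol onto the aldehyde give the pyranone lactol.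

Step 10
Reactants: 17 6-hydroxy-2H-pyran-3(6H)-one
Product: 18 (2R)-5-oxo-5,6-dihydro-2H-pyran-2-yl 2-methylpropanoate
Conditions: (iPrCO)2O, (R)-benzotetramisole (5 mol %), toluene, 0 °C
Reagents that add atoms: isobutyric anhydride, CC(C)C(=O)OC(=O)C(C)C
Why: Isothiourea-catalysed dynamic kinetic resolution by acylation: the lactol enantiomers interconvert through the open Z-keto enal while the chiral acyl-isothiouronium ion acylates one of them faster, which sets the (R)-acyloxy centre at C1 that relays all later stereochemistry.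

Step 11
Reactants: 18 (2R)-5-oxo-5,6-dihydro-2H-pyran-2-yl 2-methylpropanoate
Product: 19 (1S,2R,6R)-5-oxo-3,7-dioxabicyclo[4.1.0]heptan-2-yl 2-methylpropanoate (oxirane trans to the acyloxy group)
Conditions: tBuOOH, cat. DBU, CH2Cl2, −20 → 0 °C
Reagents that add atoms: tert-butyl hydroperoxide, CC(C)(C)OO
Why: Weitz–Scheffer nucleophilic epoxidation: the peroxide anion adds to the enone β-carbon (C6) anti to the pseudo-axial acyloxy group on the adjacent C1, and closure within the six-membered ring can only give the cis-oxirane, which sets C5 and C6.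

Step 12
Reactants: 19 epoxy ketone; 20 (E)-1,2-bis(tributylstannyl)ethene
Product: 23 (1S,2R,5S,6R)-5-[(E)-2-(tributylstannyl)ethenyl]-5-(triethylsilyloxy)-3,7-dioxabicyclo[4.1.0]heptan-2-yl 2-methylpropanoate, via (E)-2-(tributylstannyl)vinyllithium 21 (not isolated), via tertiary lithium alkoxide 22 (not isolated)
Conditions: 20, n-BuLi, THF, −78 °C; add 19, −78 °C; then TESOTf, −78 → −20 °C
Reagents that add atoms: triethylsilyl triflate, CC[Si](CC)(CC)OS(=O)(=O)C(F)(F)F
Why: Tin–lithium exchange and 1,2-addition to the most electrophilic carbonyl: the vinyllithium attacks the ketone on the face opposite the oxirane oxygen (Felkin-type, anti to the C5–O bond), which sets C4 with its oxygen syn to the oxirane, and the alkoxide is silylated in the same flask.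

Step 13
Reactants: 23 silyl ether ester
Product: 24 (1S,5S,6R)-5-[(E)-2-(tributylstannyl)ethenyl]-5-(triethylsilyloxy)-3,7-dioxabicyclo[4.1.0]heptan-2-ol (lactol, anomeric mixture)
Conditions: cat. K2CO3, MeOH, 0 °C
Reagents that add atoms: none
Why: Base-catalysed transesterification (Zemplén-type methanolysis) removes the activated anomeric ester, while tertiary TES ether, oxirane and vinylstannane are stable to catalytic carbonate.

Step 14
Reactants: 24 lactol; 7 amidomethylphosphonate
Product: 27 open-chain diol phosphonate, HOCH2(C3)–C4(OTES)[(E)-CH=CHSnBu3]–C5/C6 cis-oxirane–C1H(OH)–C2H(NH-trienoyl)[P(O)(OEt)2], C4–C6 configured as in the target, mixture at C1 and C2, via N,C-dilithio derivative of the phosphonate 25 (not isolated), via open-chain lithium alkoxide epoxy aldehyde 26 (not isolated)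
Conditions: 7, LDA (2.1 equiv), THF, −78 → −40 °C; 24, LiHMDS (1 equiv), THF, −78 °C; combine, −78 → −30 °C; AcOH quench
Reagents that add atoms: none
Why: Addition of an α-lithiated phosphonate (N,C-dianion of a secondary amide) to the aldehyde tautomer of a lactol; without a further anion-stabilising group the lithium β-oxidophosphonate does not collapse at low temperature, and the stereorandom C1 and C2 centres are removed in step 15.

Step 15
Reactants: 27 diol phosphonate
Product: 29 (2E,4E,6E)-8-methyl-N-{(1S,5R,6R)-2-oxo-5-[(E)-2-(tributylstannyl)ethenyl]-5-(triethylsilyloxy)-7-oxabicyclo[4.1.0]hept-3-en-3-yl}nona-2,4,6-trienamide, C4–C6 configured as in the target, via keto aldehyde phosphonate 28 (not isolated)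
Conditions: (COCl)2, DMSO, CH2Cl2, −78 °C; Et3N, −78 → 0 °C; then dilute with MeCN, LiCl, 0 °C → rt
Reagents that add atoms: none
Why: Both hydroxyl groups are activated as alkoxysulfonium salts before base is added, so the Swern oxidation should give keto aldehyde 28 without a lactol stage; Et3N/LiCl (Masamune–Roush conditions) then removes the doubly activated C2–H, the lithium-chelated carbanion adds to the C3 aldehyde, and syn-elimination of diethyl phosphate through the oxaphosphetane gives C2=C3. The closest known reaction type is the intramolecular Horner–Wadsworth–Emmons cyclisation of sugar-derived β-ketophosphonate aldehydes to cyclohexenones, merged with the phosphonoglycine-type olefination that makes dehydroamino acid derivatives. The carbocycle closes in a 6-(enolexo)-exo-trig addition, and the ring size allows only the alkene geometry with C1 and C4 on the same side. No stereocentre is created: C4 (quaternary) and C5/C6 (oxirane C–H) carry no acidic hydrogen and stay untouched, while all four C1/C2 diastereomers of 27 converge on one product. The step needs C2 as the only nucleophile and ring closure over intermolecular olefination; this is secured because C2–H is the only acidic C–H (the aldehyde cannot enolise), the cis-oxirane holds the C1 and C4 arms on one side, and the olefination runs at high dilution.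

Step 16
Reactants: 29 vinylstannane core; 15 iododienamide
Product: 30 4-O-triethylsilyl manumycin G
Conditions: PdCl2(MeCN)2 (10 mol %), DMF, rt, dark
Reagents that add atoms: none
Why: Stille coupling of vinylstannane and vinyl iodide, which proceeds with retention at both alkenes to give the E,E,E-triene and tolerates enone, oxirane, amide N–H and the acidic enol.

Step 17
Reactants: 30 4-O-triethylsilyl manumycin G
Product: 31 manumycin G
Conditions: HF·pyridine, pyridine, THF, 0 °C
Reagents that add atoms: none
Why: Fluoride-mediated cleavage of the tertiary TES ether under pyridine-buffered conditions that spare the oxirane, the doubly allylic carbinol and both trienamides.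

Compound list
1 | (E)-4-methylpent-2-enal | CC(C)/C=C/C=O | starting material
2 | triethyl 4-phosphonocrotonate | CCOC(=O)/C=C/CP(=O)(OCC)OCC | starting material
3 | ethyl (2E,4E,6E)-8-methylnona-2,4,6-trienoate | CCOC(=O)/C=C/C=C/C=C/C(C)C | intermediate
4 | (2E,4E,6E)-8-methylnona-2,4,6-trienoic acid | OC(=O)/C=C/C=C/C=C/C(C)C | intermediate
5 | diethyl (aminomethyl)phosphonate | NCP(=O)(OCC)OCC | starting material
6 | (2E,4E,6E)-8-methylnona-2,4,6-trienoyl chloride | ClC(=O)/C=C/C=C/C=C/C(C)C | intermediate
7 | diethyl {[(2E,4E,6E)-8-methylnona-2,4,6-trienamido]methyl}phosphonate | CC(C)/C=C/C=C/C=C/C(=O)NCP(=O)(OCC)OCC | intermediate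
8 | ethyl (E)-4-oxobut-2-enoate | CCOC(=O)/C=C/C=O | starting material
9 | ethyl (2E,4E)-5-iodopenta-2,4-dienoate | CCOC(=O)/C=C/C=C/I | intermediate
10 | (2E,4E)-5-iodopenta-2,4-dienoic acid | OC(=O)/C=C/C=C/I | intermediate
11 | cyclopentane-1,3-dione | O=C1CCC(=O)C1 | starting material
12 | 2-nitrocyclopentane-1,3-dione (enol form) | O=C1CCC(O)=C1[N+](=O)[O-] | intermediate
13 | 2-amino-3-hydroxycyclopent-2-en-1-one hydrochloride | Cl.NC1=C(O)CCC1=O | intermediate
14 | (2E,4E)-5-iodopenta-2,4-dienoyl chloride | ClC(=O)/C=C/C=C/I | intermediate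
15 | (2E,4E)-N-(2-hydroxy-5-oxocyclopent-1-en-1-yl)-5-iodopenta-2,4-dienamide | O=C(/C=C/C=C/I)NC1=C(O)CCC1=O | intermediate
16 | furfuryl alcohol | OCc1ccco1 | starting material
17 | 6-hydroxy-2H-pyran-3(6H)-one | O=C1COC(O)C=C1 | intermediate
18 | (2R)-5-oxo-5,6-dihydro-2H-pyran-2-yl 2-methylpropanoate | O=C1CO[C@H](OC(=O)C(C)C)C=C1 | intermediate
19 | (1S,2R,6R)-5-oxo-3,7-dioxabicyclo[4.1.0]heptan-2-yl 2-methylpropanoate | O=C1CO[C@H](OC(=O)C(C)C)[C@H]2O[C@@H]12 | intermediate
20 | (E)-1,2-bis(tributylstannyl)ethene | CCCC[Sn](CCCC)(CCCC)/C=C/[Sn](CCCC)(CCCC)CCCC | starting material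
21 | (E)-2-(tributylstannyl)vinyllithium | [Li]/C=C/[Sn](CCCC)(CCCC)CCCC | intermediate
22 | tertiary lithium alkoxide from 19 and 21 | [Li]O[C@@]1(/C=C/[Sn](CCCC)(CCCC)CCCC)CO[C@H](OC(=O)C(C)C)[C@H]2O[C@@H]12 | intermediate
23 | (1S,2R,5S,6R)-5-[(E)-2-(tributylstannyl)ethenyl]-5-(triethylsilyloxy)-3,7-dioxabicyclo[4.1.0]heptan-2-yl 2-methylpropanoate | CC[Si](CC)(CC)O[C@@]1(/C=C/[Sn](CCCC)(CCCC)CCCC)CO[C@H](OC(=O)C(C)C)[C@H]2O[C@@H]12 | intermediate
24 | lactol, 5-[(E)-2-(tributylstannyl)ethenyl]-5-(triethylsilyloxy)-3,7-dioxabicyclo[4.1.0]heptan-2-ol | CC[Si](CC)(CC)O[C@@]1(/C=C/[Sn](CCCC)(CCCC)CCCC)COC(O)[C@H]2O[C@@H]12 | intermediate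
25 | N,C-dilithio derivative of 7 | CCOP(=O)(OCC)C([Li])N([Li])C(=O)/C=C/C=C/C=C/C(C)C | intermediate
26 | open-chain lithium alkoxide epoxy aldehyde from 24 | [Li]OC[C@@](O[Si](CC)(CC)CC)(/C=C/[Sn](CCCC)(CCCC)CCCC)[C@@H]1O[C@@H]1C=O | intermediate
27 | open-chain diol phosphonate | OC[C@@](O[Si](CC)(CC)CC)(/C=C/[Sn](CCCC)(CCCC)CCCC)[C@@H]1O[C@@H]1C(O)C(NC(=O)/C=C/C=C/C=C/C(C)C)P(=O)(OCC)OCC | intermediate
28 | keto aldehyde phosphonate | O=C[C@@](O[Si](CC)(CC)CC)(/C=C/[Sn](CCCC)(CCCC)CCCC)[C@@H]1O[C@@H]1C(=O)C(NC(=O)/C=C/C=C/C=C/C(C)C)P(=O)(OCC)OCC | intermediate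
29 | silyl-protected epoxycyclohexenone core with trienamide and vinylstannane | CC(C)/C=C/C=C/C=C/C(=O)NC1=C[C@@](O[Si](CC)(CC)CC)(/C=C/[Sn](CCCC)(CCCC)CCCC)[C@@H]2O[C@@H]2C1=O | intermediate
30 | 4-O-triethylsilyl manumycin G | CC(C)/C=C/C=C/C=C/C(=O)NC1=C[C@@](O[Si](CC)(CC)CC)(/C=C/C=C/C=C/C(=O)NC2=C(O)CCC2=O)[C@@H]2O[C@@H]2C1=O | intermediate
31 | manumycin G | CC(C)/C=C/C=C/C=C/C(=O)NC1=C[C@@](O)(/C=C/C=C/C=C/C(=O)NC2=C(O)CCC2=O)[C@@H]2O[C@@H]2C1=O | target

Total step count: 17. Longest linear sequence: 9 steps (steps 9–17, from furfuryl alcohol).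

Steps most likely to fail

Step 14. The amidomethylphosphonate may be metalated incompletely at carbon. Deprotonation may stray to the vinylogous C8–H of the trienamide, or the lactolate may open too slowly. Any of these would leave the aldehyde unconsumed. The fallback sets out from 24 and returns at 29, and it brings in C2–N as nitromethane instead of as a phosphonate. A base-catalysed Henry reaction on 24 should give nitro diol F1. SmI2 reduction then gives amino diol F2, and acylation with acid chloride 6 gives amido diol F3. Swern oxidation gives keto aldehyde F4, whose α-amido ketone closes onto the C3 aldehyde in an intramolecular aldol reaction (DBU) to aldol F5. This is dehydrated through mesylate F6 (MsCl, Et3N) to 29.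

Step 15. A half-oxidised hydroxy aldehyde may close to a lactol and be over-oxidised to a δ-lactone. Excess activated DMSO may functionalise the acidic C2 position. Slow attack on the neopentyl-type aldehyde may also let intermolecular olefination compete. The fallback sets out from 24 and returns at 28, and it moves the C1 oxidation ahead of the C–C bond formation. Ley–Griffith oxidation of 24 gives δ-lactone F7. Acylation of dianion 25 by F7 gives hydroxy β-ketophosphonate F8 (in equilibrium with its hemiketal), in which the primary alcohol is the only oxidisable group. Dess–Martin oxidation then gives 28, which is isolated and closed in a separate operation with K2CO3/18-crown-6 in toluene at high dilution.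

Step 11. The base may expel the anomeric isobutyrate (oxidopyrylium formation and dimerisation), or the peroxide may cleave the ester faster than it adds to the enone, which would also erode the facial control. The fallback sets out from 18 and returns at 24, and it exchanges the base-labile ester before the epoxidation. Pd(0)-catalysed allylic substitution with 2-nitrobenzyl alcohol (net retention by double inversion) gives 2-nitrobenzyl glycoside F9. Weitz–Scheffer epoxidation gives epoxy ketone F10. Addition of 21 and silylation as in step 12 gives silyl ether F11, and photolysis at 365 nm releases lactol 24 under neutral conditions.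

Further compounds
F1 | step 14 | nitro diol | OC[C@@](O[Si](CC)(CC)CC)(/C=C/[Sn](CCCC)(CCCC)CCCC)[C@@H]1O[C@@H]1C(O)C[N+](=O)[O-]
F2 | step 14 | amino diol | OC[C@@](O[Si](CC)(CC)CC)(/C=C/[Sn](CCCC)(CCCC)CCCC)[C@@H]1O[C@@H]1C(O)CN
F3 | step 14 | amido diol | OC[C@@](O[Si](CC)(CC)CC)(/C=C/[Sn](CCCC)(CCCC)CCCC)[C@@H]1O[C@@H]1C(O)CNC(=O)/C=C/C=C/C=C/C(C)C
F4 | step 14 | keto aldehyde without phosphonate | O=C[C@@](O[Si](CC)(CC)CC)(/C=C/[Sn](CCCC)(CCCC)CCCC)[C@@H]1O[C@@H]1C(=O)CNC(=O)/C=C/C=C/C=C/C(C)C
F5 | step 14 | aldol (3-hydroxy-2-amidocyclohexanone) | CC(C)/C=C/C=C/C=C/C(=O)NC1C(O)[C@@](O[Si](CC)(CC)CC)(/C=C/[Sn](CCCC)(CCCC)CCCC)[C@@H]2O[C@@H]2C1=O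
F6 | step 14 | mesylate of the aldol | CC(C)/C=C/C=C/C=C/C(=O)NC1C(OS(C)(=O)=O)[C@@](O[Si](CC)(CC)CC)(/C=C/[Sn](CCCC)(CCCC)CCCC)[C@@H]2O[C@@H]2C1=O
F7 | step 15 | δ-lactone | CC[Si](CC)(CC)O[C@@]1(/C=C/[Sn](CCCC)(CCCC)CCCC)COC(=O)[C@H]2O[C@@H]12
F8 | step 15 | hydroxy β-ketophosphonate | OC[C@@](O[Si](CC)(CC)CC)(/C=C/[Sn](CCCC)(CCCC)CCCC)[C@@H]1O[C@@H]1C(=O)C(NC(=O)/C=C/C=C/C=C/C(C)C)P(=O)(OCC)OCC
F9 | step 11 | 2-nitrobenzyl glycoside of the pyranone | O=C1CO[C@H](OCc2ccccc2[N+](=O)[O-])C=C1
F10 | step 11 | epoxy ketone 2-nitrobenzyl glycoside | O=C1CO[C@H](OCc2ccccc2[N+](=O)[O-])[C@H]3O[C@@H]13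
F11 | step 11 | silyl ether vinylstannane 2-nitrobenzyl glycoside | CC[Si](CC)(CC)O[C@@]1(/C=C/[Sn](CCCC)(CCCC)CCCC)CO[C@H](OCc2ccccc2[N+](=O)[O-])[C@H]3O[C@@H]13
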